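**Retrosynthetic overview**
- The last step removes two benzyl ethers from the 5,7-di-O-benzyl coumaronochromone.
- The central furan is cut at C3–C1′ and C2–O2′, giving a 2-(methylsulfinyl)chromone and a 4-hydroxy-2,3-dihydrobenzofuran. In the forward direction an S–O bond forms first, a [3,3]-sigmatropic shift then makes C3–C1′, and ring closure with loss of MeSH follows.
- The γ-pyrone comes from 2,4-bis(benzyloxy)-6-hydroxyacetophenone, CS2 and MeI.
- The dihydrobenzofuranol comes from its 2-carboxylate and MeMgBr. The carboxylate comes from an SN2 ring closure (inversion) of an aryl-lactate mesylate, and that from aryl-copper opening of methyl (R)-glycidate, which supplies the only stereocentre.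
- Ring order: dihydrofuran first, γ-pyrone second (in parallel), central furan last. Both benzene rings are bought.

Assumption: 1,3-bis(methoxymethoxy)benzene, methyl (R)-glycidate (L-serine series) and 2,4-bis(benzyloxy)-6-hydroxyacetophenone are taken as catalogue items.

**Route**

Step 1
Reactants: 1 1,3-bis(methoxymethoxy)benzene; 2 methyl (2R)-oxirane-2-carboxylate
Product: 5 methyl (2R)-3-[2,6-bis(methoxymethoxy)phenyl]-2-hydroxypropanoate, via aryllithium 3 (not isolated), via arylmagnesium bromide 4 (not isolated)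
Conditions: n-BuLi, THF, 0 °C; MgBr2·OEt2 (1.0 equiv); CuI (10 mol %), 2, −40 → 0 °C; H2O
Reagents that add atoms: none
Why: Directed ortho-lithiation between the two MOM ethers gives the C2 anion, and the Cu-catalysed Grignard opens the glycidate at the unsubstituted C3 (SN2 epoxide opening) faster than it adds to the ester, so the stereocentre bought in 2 is carried over untouched as (R).

Step 2
Reactants: 5 methyl (2R)-3-[2,6-bis(methoxymethoxy)phenyl]-2-hydroxypropanoate
Product: 6 methyl (2R)-3-[2,6-bis(methoxymethoxy)phenyl]-2-(methanesulfonyloxy)propanoate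
Conditions: MsCl, Et3N, CH2Cl2, 0 °C
Reagents that add atoms: methanesulfonyl chloride CS(=O)(=O)Cl
Why: This is an ordinary O-sulfonylation of a secondary alcohol that does not touch the C–O bond, so (R) is retained.

Step 3
Reactants: 6 methyl (2R)-3-[2,6-bis(methoxymethoxy)phenyl]-2-(methanesulfonyloxy)propanoate
Product: 8 methyl (2S)-4-hydroxy-2,3-dihydro-1-benzofuran-2-carboxylate, via resorcinol mesylate 7 (not isolated)
Conditions: conc. HCl (cat.), MeOH, 45 °C; then K2CO3, 0 °C → rt
Reagents that add atoms: none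
Why: Acid-catalysed acetal exchange frees the two equivalent phenols, and one phenoxide then displaces the α-mesyloxy ester in a 5-exo-tet intramolecular Williamson SN2 with clean inversion, (R) → (S), with no neighbouring hydroxyl that could divert the reaction through an epoxide.

Step 4
Reactants: 8 methyl (2S)-4-hydroxy-2,3-dihydro-1-benzofuran-2-carboxylate
Product: 10 (2S)-2-(2-hydroxypropan-2-yl)-2,3-dihydro-1-benzofuran-4-ol, via methyl ketone 9 (not isolated)
Conditions: MeMgBr (4 equiv), THF, 0 °C → rt; H2O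
Reagents that add atoms: methylmagnesium bromide C[Mg]Br
Why: Double Grignard addition to the ester (one further equivalent is spent on the phenol) outruns enolisation at 0 °C, so the adjacent (S) centre is kept.

Step 5
Reactants: 11 1-[2,4-bis(benzyloxy)-6-hydroxyphenyl]ethan-1-one
Product: 13 5,7-bis(benzyloxy)-2-(methylsulfanyl)-4H-chromen-4-one, via ketene dithioacetal 12 (not isolated)
Conditions: KOtBu (3 equiv), CS2, THF, 0 °C; MeI (2 equiv), rt; then reflux
Reagents that add atoms: carbon disulfide S=C=S; iodomethane CI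
Why: Enolate dithiocarboxylation and double S-methylation give the α-oxoketene dithioacetal, whose ortho phenoxide closes the γ-pyrone by oxa-Michael addition and elimination of methanethiolate.

Step 6
Reactants: 13 5,7-bis(benzyloxy)-2-(methylsulfanyl)-4H-chromen-4-one
Product: 14 5,7-bis(benzyloxy)-2-(methylsulfinyl)-4H-chromen-4-one (racemic at sulfur)
Conditions: mCPBA (1.0 equiv), CH2Cl2, −10 °C
Reagents that add atoms: 3-chloroperbenzoic acid O=C(OO)c1cccc(Cl)c1
Why: One equivalent of peracid at low temperature stops the sulfide oxidation at the sulfoxide, and the sulfur stereocentre is irrelevant because step 7 erases it.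

Step 7
Reactants: 14 5,7-bis(benzyloxy)-2-(methylsulfinyl)-4H-chromen-4-one; 10 (2S)-2-(2-hydroxypropan-2-yl)-2,3-dihydro-1-benzofuran-4-ol
Product: 18 (S)-5,7-di-O-benzyl ether of the target coumaronochromone, via aryloxysulfonium trifluoroacetate 15 (not isolated), via 2-methylsulfanyl dihydro adduct 16 (not isolated), via tertiary trifluoroacetate 17 (not isolated)
Conditions: TFAA (2.5 equiv, added to 14 + 10, no base), CH2Cl2, −40 °C → rt; concentrate; K2CO3 (cat.), MeOH, rt
Reagents that add atoms: none
Why: Interrupted Pummerer activation ties the phenol oxygen to sulfur, the charge-accelerated [3,3]-sigmatropic rearrangement of the C3=C2–S+–O–C(aryl)=C(aryl) array (Yorimitsu-type benzofuran annulation) makes the C3–aryl bond at the only free ortho carbon, and rearomatisation, O-attack on C2 and loss of MeSH close the central furan while the carbinol stereocentre is a spectator whose tertiary OH is masked in situ as the trifluoroacetate and freed by methanolysis.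

Step 8
Reactants: 18 (S)-5,7-di-O-benzyl ether of the target coumaronochromone
Product: 19 CNP0193284.1 (S enantiomer)
Conditions: H2 (1 atm), 10 % Pd/C, EtOAc–MeOH, rt
Reagents that add atoms: none
Why: Hydrogenolysis cleaves the two aryl benzyl ethers, while the tetrasubstituted benzofuran/chromone π-system, the non-benzylic C2–O bond and the tertiary alcohol are inert.

**Compound list**
1 | 1,3-bis(methoxymethoxy)benzene | COCOc1cccc(OCOC)c1 | starting material
2 | methyl (2R)-oxirane-2-carboxylate, methyl (R)-glycidate | COC(=O)[C@H]1CO1 | starting material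
3 | 2-lithio-1,3-bis(methoxymethoxy)benzene | [Li]c1c(OCOC)cccc1OCOC | intermediate
4 | [2,6-bis(methoxymethoxy)phenyl]magnesium bromide | Br[Mg]c1c(OCOC)cccc1OCOC | intermediate
5 | methyl (2R)-3-[2,6-bis(methoxymethoxy)phenyl]-2-hydroxypropanoate | COC(=O)[C@H](O)Cc1c(OCOC)cccc1OCOC | intermediate
6 | methyl (2R)-3-[2,6-bis(methoxymethoxy)phenyl]-2-(methanesulfonyloxy)propanoate | COC(=O)[C@H](OS(C)(=O)=O)Cc1c(OCOC)cccc1OCOC | intermediate
7 | methyl (2R)-3-(2,6-dihydroxyphenyl)-2-(methanesulfonyloxy)propanoate | COC(=O)[C@H](OS(C)(=O)=O)Cc1c(O)cccc1O | intermediate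
8 | methyl (2S)-4-hydroxy-2,3-dihydro-1-benzofuran-2-carboxylate | COC(=O)[C@@H]1Cc2c(O)cccc2O1 | intermediate
9 | 1-[(2S)-4-hydroxy-2,3-dihydro-1-benzofuran-2-yl]ethan-1-one (present as its magnesium phenoxide) | CC(=O)[C@@H]1Cc2c(O)cccc2O1 | intermediate
10 | (2S)-2-(2-hydroxypropan-2-yl)-2,3-dihydro-1-benzofuran-4-ol | CC(C)(O)[C@@H]1Cc2c(O)cccc2O1 | intermediate
11 | 1-[2,4-bis(benzyloxy)-6-hydroxyphenyl]ethan-1-one | CC(=O)c1c(O)cc(OCc2ccccc2)cc1OCc1ccccc1 | starting material
12 | 1-[2,4-bis(benzyloxy)-6-hydroxyphenyl]-3,3-bis(methylsulfanyl)prop-2-en-1-one | CSC(SC)=CC(=O)c1c(O)cc(OCc2ccccc2)cc1OCc1ccccc1 | intermediate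
13 | 5,7-bis(benzyloxy)-2-(methylsulfanyl)-4H-chromen-4-one | CSc1cc(=O)c2c(OCc3ccccc3)cc(OCc3ccccc3)cc2o1 | intermediate
14 | 5,7-bis(benzyloxy)-2-(methylsulfinyl)-4H-chromen-4-one, racemic at S | CS(=O)c1cc(=O)c2c(OCc3ccccc3)cc(OCc3ccccc3)cc2o1 | intermediate
15 | [5,7-bis(benzyloxy)-4-oxochromen-2-yl](methyl){[(2S)-2-(2-hydroxypropan-2-yl)-2,3-dihydro-1-benzofuran-4-yl]oxy}sulfonium trifluoroacetate | CC(C)(O)[C@@H]1Cc2c(O[S+](C)c3cc(=O)c4c(OCc5ccccc5)cc(OCc5ccccc5)cc4o3)cccc2O1.[O-]C(=O)C(F)(F)F | intermediate
16 | ring-closed chromanone O,O,S-orthoester: C2 carries SMe and both ring oxygens, C3 carries H and the aryl carbon (new ring-fusion centres unassigned, erased on loss of MeSH) | CC(C)(O)[C@@H]1Cc2c(ccc3c2OC2(SC)Oc4cc(OCc5ccccc5)cc(OCc5ccccc5)c4C(=O)C23)O1 | intermediate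
17 | tertiary trifluoroacetate of 18 | CC(C)(OC(=O)C(F)(F)F)[C@@H]1Cc2c(ccc3c2oc2oc4cc(OCc5ccccc5)cc(OCc5ccccc5)c4c(=O)c23)O1 | intermediate
18 | (S)-5,7-bis(benzyloxy)coumaronochromone with the 3′,4′-fused 2-(2-hydroxypropan-2-yl)-2,3-dihydrofuran | CC(C)(O)[C@@H]1Cc2c(ccc3c2oc2oc4cc(OCc5ccccc5)cc(OCc5ccccc5)c4c(=O)c23)O1 | intermediate
19 | CNP0193284.1, (S)-5,7-dihydroxycoumaronochromone with the 3′,4′-fused 2-(2-hydroxypropan-2-yl)-2,3-dihydrofuran | CC(C)(O)[C@@H]1Cc2c(ccc3c2oc2oc4cc(O)cc(O)c4c(=O)c23)O1 | target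

**Totals**
- Total steps: 8.
- Longest linear sequence: 6 (steps 1, 2, 3, 4, 7, 8).

**Steps most likely to fail**

**Step 7.** The activated sulfoxide is also a strong electrophile at C2. The electron-rich phenol could instead attack C2 through oxygen, attack sulfur through its para carbon, or lose out to a normal Pummerer reaction at S–CH3. The fallback sets out from 14 and 10 and comes back at 18. Cs2CO3 in MeCN makes the phenoxide of 10 displace the sulfinyl group of 14 by addition–elimination. This gives 5,7-bis(benzyloxy)-2-{[(2S)-2-(2-hydroxypropan-2-yl)-2,3-dihydro-1-benzofuran-4-yl]oxy}-4H-chromen-4-one F1. An intramolecular Pd(II) dehydrogenative C–H/C–H coupling (Pd(OAc)2 cat., AgOAc, PivOH/DMA, 100 °C) then joins chromone C3–H to the single free ortho C–H and gives 18.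

**Step 1.** The di-ortho-substituted aryl-copper species may open the epoxide slowly, so that ester addition or bromohydrin formation takes over. The fallback sets out from 1 and 2 and comes back at 5.
- 2 is saponified (KOH, EtOH, 0 °C) to potassium (2R)-oxirane-2-carboxylate F2, which has no electrophilic carbonyl.
- The Gilman cuprate made from lithiated 1 and CuI (0.5 equiv) opens F2 at C3 to give (2R)-3-[2,6-bis(methoxymethoxy)phenyl]-2-hydroxypropanoic acid F3.
- MeI/K2CO3 in DMF esterifies the carboxylate to 5 without touching the MOM groups.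

**Step 3.** The freed phenol may lactonise onto the ester, and the 3-mesyloxy-dihydrocoumarin so formed may eliminate to a coumarin. The α-mesyloxy ester may also partly racemise in base. The fallback sets out from 5 and comes back at 8, bypassing 6. The MOM groups are cleaved first (cat. HCl, MeOH) to give methyl (2R)-3-(2,6-dihydroxyphenyl)-2-hydroxypropanoate F4. A base-free Mitsunobu cyclodehydration (PPh3, DIAD, THF, 0 °C) then activates the only alcohol, and a phenol displaces it with inversion to give 8.

**Further compounds**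
F1 | step 7 | 5,7-bis(benzyloxy)-2-{[(2S)-2-(2-hydroxypropan-2-yl)-2,3-dihydro-1-benzofuran-4-yl]oxy}-4H-chromen-4-one | CC(C)(O)[C@@H]1Cc2c(Oc3cc(=O)c4c(OCc5ccccc5)cc(OCc5ccccc5)cc4o3)cccc2O1
F2 | step 1 | potassium (2R)-oxirane-2-carboxylate | [K+].[O-]C(=O)[C@H]1CO1
F3 | step 1 | (2R)-3-[2,6-bis(methoxymethoxy)phenyl]-2-hydroxypropanoic acid | OC(=O)[C@H](O)Cc1c(OCOC)cccc1OCOC
F4 | step 3 | methyl (2R)-3-(2,6-dihydroxyphenyl)-2-hydroxypropanoate | COC(=O)[C@H](O)Cc1c(O)cccc1O
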